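Taking the common logarithm of a fraction left is an easy step, and it turns this flask into simple addition. Call a substrate's depth the number of decades it has fallen from its own charge.

all flasks: precatalyst 0.073 mol%
- delta: left-handed substrate 0.050 M; right-handed substrate 0.050 M; partner 1 equiv; the very flask that is asked about, followed so far
- gamma: left-handed substrate 0.10 M; right-handed substrate 0.10 M; partner 1 equiv; run made earlier
- flask: left-handed substrate 0.050 M; right-handed substrate 0.050 M; partner 1.00 equiv; time 80 min

| run | time / min | right-handed substrate / % | left-handed substrate / % | left-handed product / % |
|---|---|---|---|---|
| delta | 6.00 | 50.0 | 48.6 | 0 |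
| delta | 12.0 | 52.2 | 49.7 | 2.5 |
| delta | 15.0 | 50.0 | 46.4 | 4.1 |
| delta | 25.0 | 49.0 | 41.7 | 9.0 |
| delta | 30.0 | 48.5 | 38.8 | 12.7 |
| delta | 40.0 | 48.8 | 35.4 | 14.9 |
| gamma | 5.00 | 50.2 | 46.3 | 3.0 |
| gamma | 10.0 | 49.2 | 39.2 | 11.4 |
| gamma | 15.0 | 47.5 | 31.6 | 18.1 |
| gamma | 20.0 | 48.2 | 29.3 | 22.8 |
| gamma | 25.0 | 46.5 | 23.7 | 24.8 |
| gamma | 30.0 | 46.9 | 22.6 | 27.2 |

(standard deviation of a reading: 1 percentage point)

- free catalyst is single-handed; left-handed substrate and right-handed substrate are mirror images of each other, charged as a racemate, each of them at the stated concentration
- candidate steps: partner + free catalyst + left-handed substrate -> free catalyst + left-handed product; partner + free catalyst + right-handed substrate -> free catalyst + right-handed product; partner + precatalyst -> free catalyst + spent reagent; partner + free catalyst -> spent catalyst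

1. whether the excess of right-handed substrate over left-handed substrate among what is left of the two reaches 95 % by 80 min (yes / no)
2. the highest excess of right-handed substrate over left-handed substrate among what is left of the two up to 80 min

If the two candidate substrate steps run as written, both rates carry the same factor of partner and free catalyst. That factor cancels in the ratio of the two depths, however it changes with time. This ratio of left-handed depth to right-handed depth is the selectivity factor, read from the last reading of the gamma run as 12.4. That reading went deeper than the last of the delta run, but it stays rough, with a scatter of 1 percentage point on a right-handed fall of 3.1 points.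

Each decade of left-handed depth then adds 0.919 of a decade to the ratio of right-handed to left-handed substrate. An excess of 95 % needs a ratio of 39.0, so it needs a left-handed depth of 1.73. The last delta reading, with its scatter, puts this flask at a left-handed depth of 0.150 at 40.0 min.

Two views dispute the depth at 80 min. The fade side reads in the gamma run “a fade with a time constant of about 10 min as catalyst dies”, and its forecast is no, with a top of 22 %. The steady side, reckoned here, extends the straight line through the delta depths at 15.0 min and 40.0 min. That line reaches 0.338, which gives an excess of 34.3 %. This is also far short of the depth needed, so the two sides differ on the top and not on the yes or no.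

The flask gives no, with a highest excess of 29.8 %: 7.8 points above the forecast and 4.5 points below the steady line. Of the catalyst charged to this flask, free catalyst stood at 15.8 %, 35.8 % and 34.2 % at 8.00 min, 40.0 min and 80.0 min, while by the last of these times precatalyst had fallen to 25.4 % and spent catalyst had risen to 40.3 %. Left-handed substrate ended at 51 % of its charge, and that depth with 12.4 gives 30.0 %. The fade view has its region later in this flask: at 800 min, spent catalyst stands at 92.3 % and free catalyst at 6.11 % of the catalyst charged.

    partner + free catalyst + left-handed substrate → free catalyst + left-handed product (k = 380 M⁻² s⁻¹)
    partner + free catalyst + right-handed substrate → free catalyst + right-handed product (k = 33.0 M⁻² s⁻¹)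
    partner + precatalyst → free catalyst + spent reagent (k = 0.00810 M⁻¹ s⁻¹)
    partner + free catalyst → spent catalyst (k = 0.00830 M⁻¹ s⁻¹)

Left until 5.0 h, the same flask has 28 % of its left-handed substrate left, a depth of 0.553, and the rule gives 52.6 %. The computed top there is 52.7 %.

The data are calculated for an exercise, noise included.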